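# Total synthesis of the target

**Retrosynthesis**
1. Target ⇐ global MOM removal ⇐ Claisen–Schmidt condensation of the aryl methyl ketone with 4-(MOMO)benzaldehyde ⇐ E-alkene made by cross-metathesis of a 7′-vinyl tetrahydropyran (THP) with the (S)-homoallylic alcohol that also supplies C6.
2. The only non-aromatic ring, the THP, is closed from a 1,5-diol. A 4-hydroxyphenyl carbinol is dearomatized to a p-quinone methide, and oxa-1,6-addition under thermodynamic control sets C2, giving the all-equatorial ring.
3. The diol ⇐ ArMgBr + aldehyde. The aldehyde carries C3/C7′ (Ir/enamine α-allylation with a 1-arylallyl alcohol) and C4 (organocatalytic Friedel–Crafts–Michael addition of an acylphloroglucinol to an enal).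
4. The enal ⇐ acrolein cross-metathesis with the Brown-allylation alcohol. All arenes come from phenol-type feedstocks.

**Assumptions**
- The reagent or catalyst enantiomers are chosen to give C6/C3′ = S, C4 = R and C7′ = S.
- The Friedel–Crafts–Michael addition occurs at C3′ of the acetophenone, ortho to the chelated free OH.
- The hydroxy-aldehydes 10 and 15 are in ring–chain equilibrium with THP lactols.

## Steps

**Step 1**
Reactants: 1 methyl 3-(4-hydroxyphenyl)propanoate
Product: 2 methyl 3-[4-(methoxymethoxy)phenyl]propanoate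
Conditions: MOMCl, iPr2NEt, CH2Cl2, 0 °C→rt
Reagents that add atoms: chloromethyl methyl ether, ClCOC
Why: Phenol O-alkylation installs a MOM group that survives Grignard, Ru, Ir and mild-base steps; no stereocentre is formed.

**Step 2**
Reactants: 2
Product: 3 3-[4-(methoxymethoxy)phenyl]propanal
Conditions: DIBAL-H (1.1 equiv), CH2Cl2, −78 °C; Rochelle salt workup
Reagents that add atoms: none
Why: Partial ester reduction stops at the aldehyde because the aluminate hemiacetal is stable at −78 °C.

**Step 3**
Reactants: 3; 4 B-allyldiisopinocampheylborane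
Product: 5 (3S)-1-[4-(methoxymethoxy)phenyl]hex-5-en-3-ol
Conditions: Et2O, −78 °C, 3 h; then 3 M NaOH, 30% H2O2
Reagents that add atoms: 4 (allyl donor), C=CCB(C1CC2CC(C1C)C2(C)C)C1CC2CC(C1C)C2(C)C; H2O2, OO (supplies the carbinol O)
Why: Brown asymmetric allylboration proceeds through a chair Zimmerman–Traxler transition state; the Ipc ligands set the (S)-carbinol. This becomes C6 of the ring, and the same alcohol is reused for C3′ in step 12.

**Step 4**
Reactants: 5; 6 acrolein
Product: 7 (2E,5S)-5-hydroxy-7-[4-(methoxymethoxy)phenyl]hept-2-enal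
Conditions: Hoveyda–Grubbs II (5 mol%), CH2Cl2, 40 °C, 12 h (acrolein 5 equiv)
Reagents that add atoms: acrolein, C=CC=O
Why: Olefin cross-metathesis of a terminal alkene with acrolein gives the E-enal; the free secondary OH and the stereocentre are untouched.

**Step 5**
Reactants: 8 2′,4′-dihydroxy-6′-methoxyacetophenone
Product: 9 1-[2-hydroxy-4-(methoxymethoxy)-6-methoxyphenyl]ethanone
Conditions: MOMCl (1.0 equiv), iPr2NEt, CH2Cl2, 0 °C
Reagents that add atoms: chloromethyl methyl ether, ClCOC
Why: The 4′-OH (para to the carbonyl, more acidic) is alkylated selectively; the 2′-OH is H-bonded to the ketone and stays free. This leaves C3′ ortho to a free OH and very nucleophilic.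

**Step 6**
Reactants: 7; 9
Product: 10 (3R,5S)-3-[2-hydroxy-6-methoxy-4-(MOMO)-3-acetylphenyl-attached at C3′]-5-hydroxy-7-[4-(MOMO)phenyl]heptanal (aryl = 3-acetyl-2-hydroxy-4-methoxy-6-MOMO-phenyl; drawn as hydroxy-aldehyde, in equilibrium with lactols)
Conditions: (S)-diphenylprolinol TMS ether (20 mol%), PhCO2H (20 mol%), CHCl3, 0 °C→rt, 48 h (9, 1.5 equiv)
Reagents that add atoms: none
Why: Iminium-activated enal plus the electron-rich phenol C3′ undergo Friedel–Crafts conjugate addition; the catalyst shields one iminium face and sets C4 (R). Proposed new method: closest known reaction is amine-catalysed Friedel–Crafts–Michael addition of phenols to enals; here the ortho free OH directs alkylation to C3′ (ortho to OH, para to OMe), and the δ-OH/aldehyde pair equilibrates as a THP lactol.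

**Step 7**
Reactants: 11 4-hydroxybenzaldehyde
Product: 12 4-(methoxymethoxy)benzaldehyde
Conditions: MOMCl, iPr2NEt, CH2Cl2, 0 °C→rt
Reagents that add atoms: chloromethyl methyl ether, ClCOC
Why: MOM protection as in step 1.

**Step 8**
Reactants: 12; 13 vinylmagnesium bromide
Product: 14 (±)-1-[4-(methoxymethoxy)phenyl]prop-2-en-1-ol
Conditions: THF, 0 °C, 1 h; sat. NH4Cl
Reagents that add atoms: vinylmagnesium bromide, C=C[Mg]Br
Why: 1,2-Grignard addition. The racemic alcohol is fine because the Ir π-allyl in step 9 is stereoconvergent.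

**Step 9**
Reactants: 10; 14
Product: 15 (2R,3R,5S)-2-[(1S)-1-[4-(MOMO)phenyl]prop-2-en-1-yl]-3-(aryl as in 10)-5-hydroxy-7-[4-(MOMO)phenyl]heptanal
Conditions: [Ir(cod)Cl]2 (2 mol%), phosphoramidite L* (8 mol%), (S)-diphenylprolinol TMS ether (20 mol%), 3,5-(NO2)2C6H3CO2H (20 mol%), THF/dioxane, 25 °C (14, 1.5 equiv)
Reagents that add atoms: none (14 is a numbered reactant; water is lost)
Why: Proposed new method: the closest known reaction is Carreira's Ir/enamine dual-catalytic α-allylation of branched aldehydes with 1-arylallyl alcohols, here extended to a β-branched linear hydroxy-aldehyde. Ir ionizes 14 to the branched π-(1-arylallyl) complex, the enamine of 10 attacks the benzylic terminus, and L* sets C7′ (S) while keeping the vinyl group. C3 is enamine-epimerizable, so it funnels to the lactol with C3-alkyl equatorial and trans to C4-aryl, which is the required configuration.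

**Step 10**
Reactants: 15; 16 4-(TBSO)phenylmagnesium bromide (from 1-bromo-4-(TBSO)benzene + Mg)
Product: 17 1,5-diol: 1-[4-(TBSO)phenyl]-2-[(S)-1-(4-MOMO-phenyl)allyl]-3-(aryl)-7-[4-(MOMO)phenyl]heptane-1,5-diol (C1 epimeric mixture; other centres as in 15)
Conditions: 16 (5 equiv), THF, 0 °C→rt, 3 h; sat. NH4Cl
Reagents that add atoms: 16, CC(C)(C)[Si](C)(C)Oc1ccc([Mg]Br)cc1
Why: Grignard addition to the aldehyde carbon; the ring-opened lactol gives the diol. The hindered, phenoxide-chelated acetyl group is not attacked. The C1 epimers are irrelevant because C2 is re-set in step 11.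

**Step 11**
Reactants: 17
Product: 18 THP: ring (2S,3R,4R,6S), with (S)-vinyl-bearing carbon C7′; 2-(4-hydroxyphenyl), 4-aryl, 6-[2-(4-MOMO-phenyl)ethyl]
Conditions: TBAF (1.2 equiv)/AcOH (1.2 equiv), THF, rt, 1 h; then PPTS (0.5 equiv), PhMe, 70 °C, 6 h (one pot)
Reagents that add atoms: none
Why: Key step. Desilylation frees the 4-hydroxyphenyl carbinol, and acid/heat dehydrates it to the dearomatized p-quinone methide (a C2 electrophile). The C6-OH then adds in an intramolecular oxa-1,6-conjugate addition via a chair transition state. The addition is reversible, so the all-equatorial THP (2,6-cis, 2,3-trans, 3,4-trans) is the thermodynamic sink and both C2 carbinol epimers converge on it; C3, C4 and C6 were fixed earlier. Proposed new method: the closest known reactions are p-quinone-methide generation from 4-hydroxybenzyl alcohols and dehydrative etherification of 1,5-diols; here the transient dearomatization also performs stereochemical error-correction at C2.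

**Step 12**
Reactants: 18; 5
Product: 19 E-alkene THP (secondary OH at C3′ = S)
Conditions: Hoveyda–Grubbs II (10 mol%), CH2Cl2, 40 °C, 16 h (5, 3 equiv)
Reagents that add atoms: 5, C=CC[C@@H](O)CCc1ccc(OCOC)cc1
Why: Cross-metathesis joins the vinyl group with the homoallylic alcohol to give the E-1,2-disubstituted alkene (C5′=C6′) and transfers C3′ (S) from 5; ethylene is lost.

**Step 13**
Reactants: 19; 12
Product: 20 MOM-protected chalcone (E)
Conditions: KOH (10 equiv), EtOH/H2O 4:1, 40 °C, 24 h (12, 1.5 equiv)
Reagents that add atoms: none (12 is a numbered reactant; water is lost)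
Why: Claisen–Schmidt aldol condensation gives the thermodynamic E-enone; the flanking 2′-OH/6′-OMe pattern disfavours flavanone closure, and no stereocentre is touched.

**Step 14**
Reactants: 20
Product: 21 target
Conditions: 3 M HCl, MeOH/THF 1:1, 40 °C, 12 h
Reagents that add atoms: none
Why: Acidic hydrolysis of five aryl MOM acetals; all stereocentres are C–C/C–O bonds that are not epimerizable here, and the THP benzylic ether, if ionized, re-closes to the same thermodynamic isomer.

## Compound list

1 | methyl 3-(4-hydroxyphenyl)propanoate | COC(=O)CCc1ccc(O)cc1 | starting material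
2 | methyl 3-[4-(MOMO)phenyl]propanoate | COC(=O)CCc1ccc(OCOC)cc1 | intermediate
3 | 3-[4-(MOMO)phenyl]propanal | O=CCCc1ccc(OCOC)cc1 | intermediate
4 | B-allyldiisopinocampheylborane (enantiomer giving the (S)-alcohol; pinane stereocentres not drawn) | C=CCB(C1CC2CC(C1C)C2(C)C)C1CC2CC(C1C)C2(C)C | starting material
5 | (3S)-1-[4-(MOMO)phenyl]hex-5-en-3-ol | C=CC[C@@H](O)CCc1ccc(OCOC)cc1 | intermediate
6 | acrolein | C=CC=O | starting material
7 | (2E,5S)-5-hydroxy-7-[4-(MOMO)phenyl]hept-2-enal | O=C/C=C/C[C@@H](O)CCc1ccc(OCOC)cc1 | intermediate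
8 | 1-(2,4-dihydroxy-6-methoxyphenyl)ethanone | CC(=O)c1c(O)cc(O)cc1OC | starting material
9 | 1-[2-hydroxy-4-(MOMO)-6-methoxyphenyl]ethanone | CC(=O)c1c(O)cc(OCOC)cc1OC | intermediate
10 | (3R,5S)-3-aryl-5-hydroxy-7-[4-(MOMO)phenyl]heptanal | O=CC[C@H](c1c(OCOC)cc(OC)c(C(C)=O)c1O)C[C@@H](O)CCc1ccc(OCOC)cc1 | intermediate
11 | 4-hydroxybenzaldehyde | O=Cc1ccc(O)cc1 | starting material
12 | 4-(MOMO)benzaldehyde | O=Cc1ccc(OCOC)cc1 | intermediate
13 | vinylmagnesium bromide | C=C[Mg]Br | starting material
14 | (±)-1-[4-(MOMO)phenyl]prop-2-en-1-ol | C=CC(O)c1ccc(OCOC)cc1 | intermediate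
15 | (2R,3R,5S)-2-[(1S)-1-(4-MOMO-phenyl)allyl]-3-aryl-5-hydroxy-7-[4-(MOMO)phenyl]heptanal | O=C[C@@H]([C@@H](c1ccc(OCOC)cc1)C=C)[C@H](c1c(OCOC)cc(OC)c(C(C)=O)c1O)C[C@@H](O)CCc1ccc(OCOC)cc1 | intermediate
16 | 4-(TBSO)phenylmagnesium bromide | CC(C)(C)[Si](C)(C)Oc1ccc([Mg]Br)cc1 | starting material
17 | 1,5-diol (C1 epimeric mixture) | OC(c1ccc(O[Si](C)(C)C(C)(C)C)cc1)[C@@H]([C@@H](c1ccc(OCOC)cc1)C=C)[C@H](c1c(OCOC)cc(OC)c(C(C)=O)c1O)C[C@@H](O)CCc1ccc(OCOC)cc1 | intermediate
18 | 7′-vinyl THP (2S,3R,4R,6S; 7′S) | COc1cc(OCOC)c([C@@H]2C[C@H](CCc3ccc(OCOC)cc3)O[C@H](c3ccc(O)cc3)[C@H]2[C@H](C=C)c2ccc(OCOC)cc2)c(O)c1C(C)=O | intermediate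
19 | E-alkenyl THP with C3′-OH (3′S) | COc1cc(OCOC)c([C@@H]2C[C@H](CCc3ccc(OCOC)cc3)O[C@H](c3ccc(O)cc3)[C@H]2[C@H](/C=C/C[C@@H](O)CCc2ccc(OCOC)cc2)c2ccc(OCOC)cc2)c(O)c1C(C)=O | intermediate
20 | MOM-protected chalcone | COc1cc(OCOC)c([C@@H]2C[C@H](CCc3ccc(OCOC)cc3)O[C@H](c3ccc(O)cc3)[C@H]2[C@H](/C=C/C[C@@H](O)CCc2ccc(OCOC)cc2)c2ccc(OCOC)cc2)c(O)c1C(=O)/C=C/c1ccc(OCOC)cc1 | intermediate
21 | target | COc1cc(O)c([C@@H]2C[C@H](CCc3ccc(O)cc3)O[C@H](c3ccc(O)cc3)[C@H]2[C@H](/C=C/C[C@@H](O)CCc2ccc(O)cc2)c2ccc(O)cc2)c(O)c1C(=O)/C=C/c1ccc(O)cc1 | target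

**Total steps:** 14 (three of them are protecting-group preparations of building blocks).
**Longest linear sequence:** 11 steps (1→2→3→5→7→10→15→17→18→19→20→21).

**Three steps most likely to fail**
1. **Step 9 (Ir/enamine α-allylation of a β-branched hydroxy-aldehyde).** The phenol or lactol may interfere, dialkylation may compete, or C7′ selectivity may be low. Fallback: oxidize lactol 10 to the δ-lactone, form its enolate, install the 1-arylallyl group by Ir-catalysed branched allylic alkylation, then add ArLi to the lactone and reduce the hemiketal (Et3SiH/BF3) to set C2.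
2. **Step 11 (p-quinone methide cyclization).** Competing chromane closure onto the 2′-OH, MOM loss or alkene protonation could intervene. Fallback: oxidize the benzylic carbinol selectively (MnO2) to the aryl ketone, then use Et3SiH/TMSOTf reductive etherification with the C6-OH, where axial hydride delivery gives the equatorial 2,6-cis aryl.
3. **Step 6 (regio- and enantioselective Friedel–Crafts–Michael addition at C3′).** C5′ attack, lactol formation or low ee may occur. Fallback: use Rh/chiral-diene 1,4-addition of 2,6-bis(MOMO)-4-methoxyphenylboronic acid (from lithiation of 3,5-bis(MOMO)anisole between the OMOM groups, then B(OMe)3) to the corresponding enal/enoate, then install the acetyl group late by Friedel–Crafts acetylation at the two equivalent ring positions.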